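**Retrosynthetic overview**
- The target has ring A (benzene), ring B (2-hydroxy-2,3-dihydropyran-4-one, hemiketal at C2) and ring C (4-hydroxy-2-pyranone). Rings A and C are bought; ring B is the only ring made.
- Ring B is opened at O1–C8a and C2–C3. This gives an aryl methyl ketone with a C–H bond at the future C8a and a pyranonylacetic acid, carried as its trivalent iodine dicarboxylate. They are joined in one pot by ketone-directed C–H acyloxylation, Baker–Venkataraman acyl shift and hemiketal closure.
- Enabling feature: the C4 carbonyl of ring B is ortho to C8a (O=C4–C4a–C8a–H, five-membered palladacycle) and its methyl carbon C3 is 1,5 to the new ester carbonyl C2. The same ketone therefore first directs O1–C8a formation and then supplies the enolate for the C2–C3 bond, while the 3-methylbutyl group at C5 blocks the other ortho site.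
- The ketone comes from 1-(2-bromo-4-hydroxyphenyl)ethanone (O-benzylation, Negishi coupling). The acid comes from 4-hydroxy-6-methyl-2H-pyran-2-one (Mitsunobu benzylation, lateral lithiation/CO2).
- End game: neutral hydrogenolysis, then the labile C2 hemiketal centre is fixed by crystallization-induced asymmetric transformation of a chiral ammonium pyranolate salt, and the free (2R)-compound is liberated cold.

Key step: step 6

Assumption: C2 is a hemiketal carbon that epimerizes by ring–chain tautomerism whenever acid or base is present; it is taken to hold its configuration in cold, neutral, aprotic media, and the enantiomer of the resolving amine that makes the (2R)-salt the less soluble one has to be chosen by a crystallization screen.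

**Route**

Step 1
Reactants: 1 1-(2-bromo-4-hydroxyphenyl)ethanone
Product: 2 1-[4-(benzyloxy)-2-bromophenyl]ethanone
Conditions: BnBr (1.1 equiv), K2CO3, acetone, reflux
Reagents that add atoms: benzyl bromide, BrCc1ccccc1
Why: Williamson ether synthesis, in which the phenol para to the acetyl group is deprotonated by K2CO3 and the phenoxide displaces bromide from benzyl bromide (SN2), masking the oxygen that would otherwise be oxidized in step 6.

Step 2
Reactants: 2 1-[4-(benzyloxy)-2-bromophenyl]ethanone
Product: 3 1-[4-(benzyloxy)-2-(3-methylbutyl)phenyl]ethanone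
Conditions: (3-methylbutyl)zinc bromide (1.3 equiv, THF), Pd(OAc)2 (2 mol %), SPhos (4 mol %), THF, 40 °C
Reagents that add atoms: (3-methylbutyl)zinc bromide, CC(C)CC[Zn]Br
Why: Negishi coupling, with oxidative addition of zerovalent palladium into the C–Br bond activated by the ortho acetyl group, transmetalation with the ketone-tolerant primary alkylzinc reagent and reductive elimination, the bulky biaryl phosphine suppressing β-hydride elimination.

Step 3
Reactants: 4 4-hydroxy-6-methyl-2H-pyran-2-one (triacetic acid lactone)
Product: 5 4-(benzyloxy)-6-methyl-2H-pyran-2-one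
Conditions: BnOH, PPh3, diisopropyl azodicarboxylate, THF, 0 → 20 °C
Reagents that add atoms: benzyl alcohol, OCc1ccccc1
Why: Mitsunobu reaction, in which the acidic 4-hydroxy-2-pyranone (a vinylogous carboxylic acid) is alkylated on O4 by the alkoxyphosphonium ion of benzyl alcohol, avoiding the C3-alkylation that benzyl halides and base can give.

Step 4
Reactants: 5 4-(benzyloxy)-6-methyl-2H-pyran-2-one
Product: 6 [4-(benzyloxy)-2-oxo-2H-pyran-6-yl]acetic acid
Conditions: LiN(i-Pr)2 (2.2 equiv), THF, −78 °C; CO2 (gas), −78 → −40 °C; cold 1 M HCl to pH 2–3, extraction below 10 °C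
Reagents that add atoms: carbon dioxide, O=C=O
Why: Lateral (vinylogous) lithiation–carboxylation, in which deprotonation of the 6-methyl group gives a delocalized lithium trienolate that adds to CO2 at the exocyclic carbon (a known reactivity pattern of 4-alkoxy-6-methyl-2-pyranones), the second equivalent of base covering the more acidic CH2 of the product.

Step 5
Reactants: 6 [4-(benzyloxy)-2-oxo-2H-pyran-6-yl]acetic acid
Product: 7 [bis({[4-(benzyloxy)-2-oxo-2H-pyran-6-yl]acetyl}oxy)iodo]benzene
Conditions: PhI(OAc)2 (0.5 equiv relative to 6), PhCl, 40 °C, 20 mbar, repeated co-evaporation, dark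
Reagents that add atoms: (diacetoxyiodo)benzene, CC(=O)OI(OC(C)=O)c1ccccc1
Why: Ligand exchange at trivalent iodine, in which both acetates of PhI(OAc)2 are replaced by the non-volatile acid 6 and the equilibrium is pulled over by distilling off acetic acid, the standard preparation of [bis(acyloxy)iodo]arenes.

Step 6
Reactants: 3 1-[4-(benzyloxy)-2-(3-methylbutyl)phenyl]ethanone; 7 [bis({[4-(benzyloxy)-2-oxo-2H-pyran-6-yl]acetyl}oxy)iodo]benzene
Product: 10 rac-7-(benzyloxy)-2-{[4-(benzyloxy)-2-oxo-2H-pyran-6-yl]methyl}-2-hydroxy-5-(3-methylbutyl)-2,3-dihydro-4H-chromen-4-one, via aryl ester 8 (not isolated), via open-chain diketone 9 (not isolated)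
Conditions: 3 (1.2 equiv), 7 (1.0 equiv), Pd(MeCN)4(BF4)2 (10 mol %), ClCH2CH2Cl, 60 °C, dark; evaporate; THF, LiN(SiMe3)2 (5.5 equiv), −78 → −20 °C; AcOH, −78 °C; pH 7 phosphate buffer, 20 °C
Reagents that add atoms: none
Why: Proposed new method: the C4 ketone oxygen of 3 steers cationic divalent palladium into the only free ortho C–H bond (the future C8a) through a five-membered palladacycle, iodane 7 oxidizes this to a tetravalent palladium carboxylate and C–O reductive elimination gives aryl ester 8 with the new O1–C8a bond; the closest known reaction is the ketone-directed ortho C–H trifluoroacetoxylation of aryl ketones with Pd(O2CCF3)2 and PhI(O2CCF3)2, and the extension lies in transferring a functionalized carboxylate, which is why 7 is the sole carboxylate source and a carboxylate-free cationic catalyst is used. LiN(SiMe3)2 then enolizes the acetyl CH3 (C3) and the acyl group moves from O1 to C3 (Baker–Venkataraman rearrangement through a six-membered cyclic tetrahedral intermediate, or the equivalent E1cB ketene/phenoxide recombination), which makes the C2–C3 bond and, after the acetic acid quench, diketone 9. Ring B then closes by 6-exo-trig addition of the freed phenol O1–H to the C2 ketone; the 3-methylbutyl group at C5 twists the aryl ketone out of conjugation, which disfavours the chelated open enol and should make the hemiketal the resting form. The C2 stereocentre arises here without any controlling element (racemic, epimerizable) and is set in step 7. The selectivity needed is the ortho C–H bond over the nucleophilic C3/C5 positions of the pyranone and the benzylic CH2 groups, secured by chelation-assisted palladation and by the C5 side chain blocking the second ortho site, while exclusion of acetate and trifluoroacetate prevents a wrong ester.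

Step 7
Reactants: 10 rac-7-(benzyloxy)-2-{[4-(benzyloxy)-2-oxo-2H-pyran-6-yl]methyl}-2-hydroxy-5-(3-methylbutyl)-2,3-dihydro-4H-chromen-4-one
Product: 12 N,N-dimethyl-1-phenylethanaminium 6-{[(2R)-2,7-dihydroxy-5-(3-methylbutyl)-4-oxo-3,4-dihydro-2H-chromen-2-yl]methyl}-2-oxo-2H-pyran-4-olate, via racemic hemiketal 11 (not isolated)
Conditions: H2 (1 atm), Pd/C (10 wt % Pd), EtOAc, 20 °C; filter; N,N-dimethyl-1-phenylethanamine (1.1 equiv, enantiomer chosen for the 2R configuration of 12), i-PrOAc/heptane, seeding, 20 → 0 °C, slurry 48 h; filter
Reagents that add atoms: N,N-dimethyl-1-phenylethanamine, CC(N(C)C)c1ccccc1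
Why: Hydrogenolysis cleaves the aryl benzyl ether and the vinylogous benzyl ester under neutral conditions, after which the amine forms the ammonium salt of the acidic pyranone 4-OH and also catalyses ring–chain tautomerism of the hemiketal, so that both C2 epimers interconvert in solution while the less soluble diastereomeric salt crystallizes (crystallization-induced asymmetric transformation, as when a single anomer crystallizes from a mutarotating sugar), the C2 configuration thus being set under thermodynamic control by the lattice of the chiral salt.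

Step 8
Reactants: 12 N,N-dimethyl-1-phenylethanaminium 6-{[(2R)-2,7-dihydroxy-5-(3-methylbutyl)-4-oxo-3,4-dihydro-2H-chromen-2-yl]methyl}-2-oxo-2H-pyran-4-olate
Product: 13 (2R)-2,7-dihydroxy-2-[(4-hydroxy-2-oxo-2H-pyran-6-yl)methyl]-5-(3-methylbutyl)-2,3-dihydro-4H-chromen-4-one
Conditions: EtOAc / 5% aq. citric acid, 0 °C, short contact; Na2SO4; evaporate below 10 °C; store cold and dry
Reagents that add atoms: none
Why: Acid–base liberation, in which proton transfer from a weak acid to the pyranolate in a cold two-phase system takes the amine into water without a base or a strong acid reaching the hemiketal, so the C2 configuration fixed in step 7 should be carried into the product.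

**Compound list**
1 | 1-(2-bromo-4-hydroxyphenyl)ethanone | CC(=O)c1ccc(O)cc1Br | starting material
2 | 1-[4-(benzyloxy)-2-bromophenyl]ethanone | CC(=O)c1ccc(OCc2ccccc2)cc1Br | intermediate
3 | 1-[4-(benzyloxy)-2-(3-methylbutyl)phenyl]ethanone | CC(=O)c1ccc(OCc2ccccc2)cc1CCC(C)C | intermediate
4 | 4-hydroxy-6-methyl-2H-pyran-2-one | Cc1cc(O)cc(=O)o1 | starting material
5 | 4-(benzyloxy)-6-methyl-2H-pyran-2-one | Cc1cc(OCc2ccccc2)cc(=O)o1 | intermediate
6 | [4-(benzyloxy)-2-oxo-2H-pyran-6-yl]acetic acid | OC(=O)Cc1cc(OCc2ccccc2)cc(=O)o1 | intermediate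
7 | [bis({[4-(benzyloxy)-2-oxo-2H-pyran-6-yl]acetyl}oxy)iodo]benzene | O=C(Cc1cc(OCc2ccccc2)cc(=O)o1)OI(OC(=O)Cc1cc(OCc2ccccc2)cc(=O)o1)c1ccccc1 | intermediate
8 | 2-acetyl-5-(benzyloxy)-3-(3-methylbutyl)phenyl [4-(benzyloxy)-2-oxo-2H-pyran-6-yl]acetate | CC(=O)c1c(CCC(C)C)cc(OCc2ccccc2)cc1OC(=O)Cc1cc(OCc2ccccc2)cc(=O)o1 | intermediate
9 | 1-[4-(benzyloxy)-2-hydroxy-6-(3-methylbutyl)phenyl]-4-[4-(benzyloxy)-2-oxo-2H-pyran-6-yl]butane-1,3-dione | CC(C)CCc1cc(OCc2ccccc2)cc(O)c1C(=O)CC(=O)Cc1cc(OCc2ccccc2)cc(=O)o1 | intermediate
10 | rac-7-(benzyloxy)-2-{[4-(benzyloxy)-2-oxo-2H-pyran-6-yl]methyl}-2-hydroxy-5-(3-methylbutyl)-2,3-dihydro-4H-chromen-4-one | CC(C)CCc1cc(OCc3ccccc3)cc2OC(O)(Cc4cc(OCc5ccccc5)cc(=O)o4)CC(=O)c12 | intermediate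
11 | rac-2,7-dihydroxy-2-[(4-hydroxy-2-oxo-2H-pyran-6-yl)methyl]-5-(3-methylbutyl)-2,3-dihydro-4H-chromen-4-one | CC(C)CCc1cc(O)cc2OC(O)(Cc3cc(O)cc(=O)o3)CC(=O)c12 | intermediate
12 | N,N-dimethyl-1-phenylethanaminium 6-{[(2R)-2,7-dihydroxy-5-(3-methylbutyl)-4-oxo-3,4-dihydro-2H-chromen-2-yl]methyl}-2-oxo-2H-pyran-4-olate (amine stereochemistry not shown here or in step 7) | CC(C)CCc1cc(O)cc2c1C(=O)C[C@@](O)(Cc1cc([O-])cc(=O)o1)O2.CC([NH+](C)C)c1ccccc1 | intermediate
13 | (2R)-2,7-dihydroxy-2-[(4-hydroxy-2-oxo-2H-pyran-6-yl)methyl]-5-(3-methylbutyl)-2,3-dihydro-4H-chromen-4-one | CC(C)CCc1cc(O)cc2c1C(=O)C[C@@](O)(Cc1cc(O)cc(=O)o1)O2 | target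

**Step count and risks**

Total step count: 8. Longest linear sequence: 6 steps (steps 3, 4, 5, 6, 7, 8, from 4-hydroxy-6-methyl-2H-pyran-2-one).

Steps most likely to fail:

1. Step 6 (proposed new method). Cyclopalladation directed by the weakly donating ketone may be outrun by loss of CO2 from the pyranonylacetate ligands of 7 or by oxidation of the electron-rich pyranone ring, so that no aryl ester forms; the acyl shift itself is not the concern. The fallback uses known chemistry, sets out from 3 and uses acid 6 directly, so step 5 is not needed. Ketone 3 is oxygenated at the same C–H bond by the known ketone-directed trifluoroacetoxylation (Pd(O2CCF3)2 as catalyst, PhI(O2CCF3)2, ClCH2CH2Cl, 80 °C) to 2-acetyl-5-(benzyloxy)-3-(3-methylbutyl)phenyl trifluoroacetate F1. The NaHCO3/MeOH work-up cleaves this to 1-[4-(benzyloxy)-2-hydroxy-6-(3-methylbutyl)phenyl]ethanone F2. F2 is esterified with 6 (EDC·HCl, DMAP, CH2Cl2, 0 °C) to ester 8, now isolated, and 8 is rearranged with LiN(SiMe3)2 in THF and quenched as in step 6. The fallback comes back to the route at 10.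

2. Step 7. The pyranone C5=C6 bond may be saturated under H2, neither diastereomeric salt may crystallize, epimerization in the slurry may be too slow, or the amine may induce dehydration of the hemiketal to the chromone. The fallback sets out from 10 and replaces the crystallization-driven transformation by a chromatographic resolution. The benzyl groups are removed by transfer hydrogenolysis (1,4-cyclohexadiene, Pd/C, EtOAc) and racemic 11 is isolated. It is separated by preparative supercritical-fluid chromatography on a polysaccharide carbamate phase at low temperature, and the (2S)-fraction is re-equilibrated with a trace of triethylamine and recycled. The fallback comes back at 13 and bypasses 12; it makes no compound outside the list (F0).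

3. Step 4. Deprotonation at ring C3 may compete with lateral deprotonation, and acid 6 may lose CO2 during the acidic work-up. The fallback sets out from 4. LiN(i-Pr)2 (3.2 equiv, THF, −78 °C) converts 4 into its O,C-dianion, in which the 4-oxide shuts down ring deprotonation, and dimethyl carbonate acylates it to methyl (4-hydroxy-2-oxo-2H-pyran-6-yl)acetate F3. Mitsunobu benzylation as in step 3 gives methyl [4-(benzyloxy)-2-oxo-2H-pyran-6-yl]acetate F4. The methyl ester is cleaved with Me3SnOH (ClCH2CH2Cl, 60 °C). The fallback comes back at 6 and bypasses 5.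

Further compounds
F1 | step 6 | 2-acetyl-5-(benzyloxy)-3-(3-methylbutyl)phenyl trifluoroacetate | CC(=O)c1c(CCC(C)C)cc(OCc2ccccc2)cc1OC(=O)C(F)(F)F
F2 | step 6 | 1-[4-(benzyloxy)-2-hydroxy-6-(3-methylbutyl)phenyl]ethanone | CC(=O)c1c(CCC(C)C)cc(OCc2ccccc2)cc1O
F0 | step 7 | none | none
F3 | step 4 | methyl (4-hydroxy-2-oxo-2H-pyran-6-yl)acetate | COC(=O)Cc1cc(O)cc(=O)o1
F4 | step 4 | methyl [4-(benzyloxy)-2-oxo-2H-pyran-6-yl]acetate | COC(=O)Cc1cc(OCc2ccccc2)cc(=O)o1
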